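**Plan**

1. Numbering runs from the ester carbonyl (C1) to the bromoalkene carbon (C20). The retrosynthesis cuts C10–C11 (alkyne/alkenyl iodide coupling), then C9≡C10 (one-carbon homologation of a C9 aldehyde), then C6=C7 together with C1=C2 (metathesis), and last O–C5 (allylic etherification). The C11–C20 bromo-iodo-diene is cut at both alkenes back to octane-1,8-diol.
2. Enabling feature: the ether carbon C5 with C2, C3, C4 and C6 can be read as an opened cyclopentene. A cyclopent-2-enyl ether of a but-3-en-2-ol therefore contains both the oxolane ring (O, C5, C6, C7, C8) and the C1–C4 arm.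
3. Forward: ether 8 is joined from two small pieces. One metathesis step closes the only ring as a 2,5-dihydrofuran and releases the but-3-enyl arm (9). C1 is then raised to the methyl ester, the ring alkene is hydrogenated, C9 is turned into the alkyne, and the C11–C20 chain is attached last.
4. Stereochemistry: C8 comes from hydrolytic kinetic resolution of 2-vinyloxirane. C5 comes from ligand control in the palladium etherification of a meso cyclopentenyl π-allyl complex, so the trans relationship results from two independently set centers. The 11E alkene comes from a Takai olefination and the 19Z alkene from a bromo-Wittig reaction.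

Key step: step 6

Remark on the chemistry: the (R,R) catalyst in step 1 and the (S,S) ligand in step 5 are assigned from the usual sense of induction of these catalyst families (terminal epoxides; cyclic meso π-allyl complexes); if either sense proves opposite on these substrates, the mirror-image catalyst is taken and nothing else changes.

**Route**

Step 1
Reactants: 1 (±)-2-vinyloxirane
Product: 2 (2S)-but-3-ene-1,2-diol
Conditions: (R,R)-(salen)Co(OAc) (0.5 mol%; salen = N,N'-bis(3,5-di-tert-butylsalicylidene)cyclohexane-1,2-diamine), H2O (0.45 equiv), THF, 0 °C to rt; unreacted epoxide evaporated, diol distilled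
Reagents that add atoms: water, O
Why: Hydrolytic kinetic resolution with the trivalent cobalt salen acetate delivers water to the terminal CH2 of the (S)-epoxide much faster than to its mirror image, so that with less than half an equivalent of water the diol should form in high enantiomeric purity with the future C8 center untouched, and any minor enantiomer is expected to be removed later as a diastereomer of 8 or 9.

Step 2
Reactants: 2 (2S)-but-3-ene-1,2-diol
Product: 3 (2S)-1-{[tert-butyl(diphenyl)silyl]oxy}but-3-en-2-ol
Conditions: TBDPSCl (1.05 equiv), imidazole, CH2Cl2, 0 °C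
Reagents that add atoms: tert-butyl(chloro)diphenylsilane, CC(C)(C)[Si](Cl)(c1ccccc1)c1ccccc1
Why: Silyl ether formation with a bulky chlorosilane is selective for the primary hydroxyl and leaves the secondary allylic hydroxyl free for the etherification.

Step 3
Reactants: 4 cyclopent-2-en-1-one
Product: 5 (±)-cyclopent-2-en-1-ol
Conditions: NaBH4, CeCl3·7H2O, MeOH, 0 °C
Reagents that add atoms: none
Why: Luche reduction gives clean 1,2-reduction of the enone, and the racemate suffices because the configuration of this carbon is erased at the π-allyl stage of step 5.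

Step 4
Reactants: 5 (±)-cyclopent-2-en-1-ol
Product: 6 (±)-tert-butyl cyclopent-2-en-1-yl carbonate
Conditions: Boc2O, Bu4NHSO4 (5 mol%), 30% aq NaOH, CH2Cl2, 0 °C to rt
Reagents that add atoms: di-tert-butyl dicarbonate, CC(C)(C)OC(=O)OC(=O)OC(C)(C)C
Why: Phase-transfer acylation of the alcohol gives an allylic tert-butyl carbonate that ionises readily with zerovalent palladium and leaves only poorly nucleophilic tert-butoxide behind.

Step 5
Reactants: 3 (2S)-1-{[tert-butyl(diphenyl)silyl]oxy}but-3-en-2-ol; 6 (±)-tert-butyl cyclopent-2-en-1-yl carbonate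
Product: 8 tert-butyl{[(2S)-2-[(1R)-cyclopent-2-en-1-yloxy]but-3-en-1-yl]oxy}diphenylsilane, via zinc bis-alkoxide 7 (not isolated)
Conditions: 3, Et2Zn (0.5 equiv), THF, 0 °C to rt; then 6 (1.5 equiv), Pd2(dba)3·CHCl3 (2.5 mol%), (S,S)-DACH-phenyl Trost ligand (7.5 mol%), THF, rt; NH4Cl work-up
Reagents that add atoms: none
Why: In this palladium-catalysed asymmetric allylic etherification (Tsuji–Trost type, zinc alkoxide as oxygen nucleophile) both enantiomers of 6 ionise to the same meso cyclopentenyl π-allyl palladium complex and the chiral diphosphine steers the alkoxide to one of the two enantiotopic termini, which sets C5 as R independently of the C8 center carried by 3.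

Step 6
Reactants: 8 tert-butyl{[(2S)-2-[(1R)-cyclopent-2-en-1-yloxy]but-3-en-1-yl]oxy}diphenylsilane
Product: 9 tert-butyl{[(2S,5R)-5-(but-3-en-1-yl)-2,5-dihydrofuran-2-yl]methoxy}diphenylsilane
Conditions: second-generation Grubbs catalyst RuCl2(=CHPh)(PCy3)(H2IMes) (5 mol%), ethylene (1 atm), CH2Cl2 (0.01 M), rt to 40 °C
Reagents that add atoms: ethylene, C=C
Why: Ring-rearrangement metathesis, a ring-opening/ring-closing domino: the ruthenium methylidene formed under ethylene exchanges onto the monosubstituted vinyl group to give an alkylidene at C7, this adds across the cyclopentene double bond through a ruthenacyclobutane, and cycloreversion forms C6=C7 while leaving a new alkylidene at C2 that ethylene caps as the C1=C2 terminal alkene. The closest known reaction type is the rearrangement of cycloalkenyl allyl ethers into 2,5-dihydrofurans carrying an ω-alkenyl chain. The one ring that closes, the 2,5-dihydrofuran (O, C5, C6, C7, C8), does so by ring-closing metathesis of the C7 carbene onto the nearer cyclopentene carbon, a five-membered closure preferred over the seven-membered ring that the farther carbon would give. No stereocenter is made: C5 and C8 are sp3 allylic carbons whose four bonds stay intact, so the trans relationship fixed in step 5 passes unchanged into 9. The step needs initiation at the vinyl group and a monomeric product, and both are secured by substrate and conditions: the terminal alkene is the least hindered site for the carbene, while high dilution, the ethylene atmosphere and the release of cyclopentene strain work against oligomers.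

Step 7
Reactants: 9 tert-butyl{[(2S,5R)-5-(but-3-en-1-yl)-2,5-dihydrofuran-2-yl]methoxy}diphenylsilane
Product: 11 4-[(2R,5S)-5-({[tert-butyl(diphenyl)silyl]oxy}methyl)-2,5-dihydrofuran-2-yl]butan-1-ol, via B-alkyl-9-BBN adduct 10 (not isolated)
Conditions: 9-BBN (1.3 equiv), THF, 0 °C to rt; then 3 M NaOH, 30% H2O2, 0 °C to rt
Reagents that add atoms: hydrogen peroxide, OO
Why: Anti-Markovnikov hydroboration–oxidation with 9-BBN should take the monosubstituted terminal alkene far faster than the cis-disubstituted ring alkene, placing boron and then oxygen on C1.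

Step 8
Reactants: 11 4-[(2R,5S)-5-({[tert-butyl(diphenyl)silyl]oxy}methyl)-2,5-dihydrofuran-2-yl]butan-1-ol
Product: 12 4-[(2R,5S)-5-({[tert-butyl(diphenyl)silyl]oxy}methyl)oxolan-2-yl]butan-1-ol
Conditions: H2 (1 atm), PtO2 (5 mol%), EtOAc, rt
Reagents that add atoms: none
Why: Catalytic hydrogenation over platinum saturates the ring alkene with little tendency to move the double bond into an enol ether position (which would erase C5 or C8) or to cleave the allylic C–O bonds.

Step 9
Reactants: 12 4-[(2R,5S)-5-({[tert-butyl(diphenyl)silyl]oxy}methyl)oxolan-2-yl]butan-1-ol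
Product: 14 4-[(2R,5S)-5-({[tert-butyl(diphenyl)silyl]oxy}methyl)oxolan-2-yl]butanoic acid, via aldehyde 13 (not isolated)
Conditions: TEMPO (20 mol%), PhI(OAc)2 (2.4 equiv), MeCN/H2O 1:1, rt
Reagents that add atoms: water, O
Why: Oxoammonium (TEMPO) oxidation takes the primary alcohol to the aldehyde and, through its hydrate, on to the acid, while the silyl ether and the cyclic ether are inert.

Step 10
Reactants: 14 4-[(2R,5S)-5-({[tert-butyl(diphenyl)silyl]oxy}methyl)oxolan-2-yl]butanoic acid
Product: 15 methyl 4-[(2R,5S)-5-({[tert-butyl(diphenyl)silyl]oxy}methyl)oxolan-2-yl]butanoate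
Conditions: MeI, K2CO3, DMF, rt
Reagents that add atoms: iodomethane, CI
Why: SN2 O-alkylation of the carboxylate gives the methyl ester without touching either stereocenter.

Step 11
Reactants: 15 methyl 4-[(2R,5S)-5-({[tert-butyl(diphenyl)silyl]oxy}methyl)oxolan-2-yl]butanoate
Product: 16 methyl 4-[(2R,5S)-5-(hydroxymethyl)oxolan-2-yl]butanoate
Conditions: TBAF (1.5 equiv), AcOH (1.5 equiv), THF, 0 °C to rt
Reagents that add atoms: none
Why: Fluoride-mediated desilylation frees the C9 alcohol, with acetic acid buffering the medium so that the methyl ester is not hydrolysed.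

Step 12
Reactants: 16 methyl 4-[(2R,5S)-5-(hydroxymethyl)oxolan-2-yl]butanoate
Product: 17 methyl 4-[(2R,5S)-5-formyloxolan-2-yl]butanoate
Conditions: Dess–Martin periodinane (1.3 equiv), CH2Cl2, 0 °C to rt; used crude
Reagents that add atoms: none
Why: Dess–Martin oxidation is mild and non-basic, which should keep the α-alkoxy aldehyde from epimerising at C8.

Step 13
Reactants: 17 methyl 4-[(2R,5S)-5-formyloxolan-2-yl]butanoate
Product: 18 methyl 4-[(2R,5S)-5-ethynyloxolan-2-yl]butanoate
Conditions: dimethyl (1-diazo-2-oxopropyl)phosphonate (1.5 equiv), K2CO3 (2 equiv), MeOH, 0 °C to rt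
Reagents that add atoms: dimethyl (1-diazo-2-oxopropyl)phosphonate, CC(=O)C(=[N+]=[N-])P(=O)(OC)OC
Why: In the Ohira–Bestmann variant of the Seyferth–Gilbert homologation the diazomethylphosphonate anion released by methanolysis adds to the aldehyde and, after loss of phosphate and dinitrogen with a 1,2-hydrogen shift, gives the terminal alkyne (C10), while carbonate in methanol leaves the methyl ester as it is and is expected to spare C8.

Step 14
Reactants: 19 octane-1,8-diol
Product: 20 8-{[tert-butyl(dimethyl)silyl]oxy}octan-1-ol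
Conditions: 19 (3 equiv), TBSCl (1 equiv), imidazole, THF/DMF, 0 °C to rt
Reagents that add atoms: tert-butyl(chloro)dimethylsilane, CC(C)(C)[Si](C)(C)Cl
Why: Statistical monosilylation with the cheap diol in excess should give mainly the mono-ether, and the water-soluble excess diol is washed out.

Step 15
Reactants: 20 8-{[tert-butyl(dimethyl)silyl]oxy}octan-1-ol
Product: 21 8-{[tert-butyl(dimethyl)silyl]oxy}octanal
Conditions: TEMPO (10 mol%), PhI(OAc)2 (1.1 equiv), CH2Cl2, rt
Reagents that add atoms: none
Why: TEMPO-catalysed oxidation in the absence of water stops at the aldehyde and tolerates the silyl ether.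

Step 16
Reactants: 21 8-{[tert-butyl(dimethyl)silyl]oxy}octanal
Product: 22 tert-butyl{[(8E)-9-iodonon-8-en-1-yl]oxy}dimethylsilane
Conditions: CrCl2 (6 equiv), CHI3 (2 equiv), THF/1,4-dioxane, 0 °C to rt
Reagents that add atoms: iodoform, IC(I)I
Why: In the Takai olefination the geminal dichromium species from iodoform adds to the aldehyde and eliminates through the less crowded arrangement, which should give the (E)-alkenyl iodide (C11=C12).

Step 17
Reactants: 22 tert-butyl{[(8E)-9-iodonon-8-en-1-yl]oxy}dimethylsilane
Product: 23 (8E)-9-iodonon-8-en-1-ol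
Conditions: camphorsulfonic acid (10 mol%), MeOH, rt
Reagents that add atoms: none
Why: Acid-catalysed methanolysis removes the primary TBS ether under conditions to which the alkenyl iodide is inert.

Step 18
Reactants: 23 (8E)-9-iodonon-8-en-1-ol
Product: 24 (8E)-9-iodonon-8-enal
Conditions: TEMPO (10 mol%), PhI(OAc)2 (1.1 equiv), CH2Cl2, rt
Reagents that add atoms: none
Why: The same anhydrous TEMPO oxidation gives the aldehyde without affecting the alkenyl iodide.

Step 19
Reactants: 24 (8E)-9-iodonon-8-enal
Product: 25 (1Z,9E)-1-bromo-10-iododeca-1,9-diene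
Conditions: Ph3PCH2Br+ Br− (1.5 equiv), KOt-Bu (1.4 equiv), THF, −78 °C; then 24, −78 to −40 °C
Reagents that add atoms: (bromomethyl)triphenylphosphonium bromide, BrC[P+](c1ccccc1)(c1ccccc1)c1ccccc1.[Br-]
Why: The Wittig reaction of the non-stabilised α-bromo ylide under kinetic control at low temperature should favour the (Z)-bromoalkene (C19=C20), and the slight deficit of base protects product and alkenyl iodide from elimination.

Step 20
Reactants: 18 methyl 4-[(2R,5S)-5-ethynyloxolan-2-yl]butanoate; 25 (1Z,9E)-1-bromo-10-iododeca-1,9-diene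
Product: 26 methyl 4-[(2R,5S)-5-[(3E,11Z)-12-bromododeca-3,11-dien-1-yn-1-yl]oxolan-2-yl]butanoate
Conditions: 25 (1.2 equiv), Pd(PPh3)4 (5 mol%), CuI (10 mol%), Et3N, THF (degassed), rt
Reagents that add atoms: none
Why: Sonogashira coupling forms C10–C11 with retention of both alkene geometries, because zerovalent palladium inserts into the alkenyl C–I bond much faster than into the alkenyl C–Br bond at room temperature.

**Compound list**

1 | (±)-2-vinyloxirane | C=CC1CO1 | starting material
2 | (2S)-but-3-ene-1,2-diol | C=C[C@@H](CO)O | intermediate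
3 | (2S)-1-{[tert-butyl(diphenyl)silyl]oxy}but-3-en-2-ol | C=C[C@@H](CO[Si](c1ccccc1)(c1ccccc1)C(C)(C)C)O | intermediate
4 | cyclopent-2-en-1-one | O=C1C=CCC1 | starting material
5 | (±)-cyclopent-2-en-1-ol | OC1C=CCC1 | intermediate
6 | (±)-tert-butyl cyclopent-2-en-1-yl carbonate | CC(C)(C)OC(=O)OC1C=CCC1 | intermediate
7 | zinc bis[(2S)-1-{[tert-butyl(diphenyl)silyl]oxy}but-3-en-2-olate], formed in the flask | C=C[C@@H](CO[Si](c1ccccc1)(c1ccccc1)C(C)(C)C)O[Zn]O[C@@H](C=C)CO[Si](c1ccccc1)(c1ccccc1)C(C)(C)C | intermediate
8 | tert-butyl{[(2S)-2-[(1R)-cyclopent-2-en-1-yloxy]but-3-en-1-yl]oxy}diphenylsilane | C=C[C@@H](CO[Si](c1ccccc1)(c1ccccc1)C(C)(C)C)O[C@H]1C=CCC1 | intermediate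
9 | tert-butyl{[(2S,5R)-5-(but-3-en-1-yl)-2,5-dihydrofuran-2-yl]methoxy}diphenylsilane | C=CCC[C@@H]1C=C[C@@H](CO[Si](c2ccccc2)(c2ccccc2)C(C)(C)C)O1 | intermediate
10 | 9-{4-[(2R,5S)-5-({[tert-butyl(diphenyl)silyl]oxy}methyl)-2,5-dihydrofuran-2-yl]butyl}-9-borabicyclo[3.3.1]nonane, formed in the flask | C(CCC[C@@H]1C=C[C@@H](CO[Si](c2ccccc2)(c2ccccc2)C(C)(C)C)O1)B1C2CCCC1CCC2 | intermediate
11 | 4-[(2R,5S)-5-({[tert-butyl(diphenyl)silyl]oxy}methyl)-2,5-dihydrofuran-2-yl]butan-1-ol | OCCCC[C@@H]1C=C[C@@H](CO[Si](c2ccccc2)(c2ccccc2)C(C)(C)C)O1 | intermediate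
12 | 4-[(2R,5S)-5-({[tert-butyl(diphenyl)silyl]oxy}methyl)oxolan-2-yl]butan-1-ol | OCCCC[C@@H]1CC[C@@H](CO[Si](c2ccccc2)(c2ccccc2)C(C)(C)C)O1 | intermediate
13 | 4-[(2R,5S)-5-({[tert-butyl(diphenyl)silyl]oxy}methyl)oxolan-2-yl]butanal, formed in the flask | O=CCCC[C@@H]1CC[C@@H](CO[Si](c2ccccc2)(c2ccccc2)C(C)(C)C)O1 | intermediate
14 | 4-[(2R,5S)-5-({[tert-butyl(diphenyl)silyl]oxy}methyl)oxolan-2-yl]butanoic acid | OC(=O)CCC[C@@H]1CC[C@@H](CO[Si](c2ccccc2)(c2ccccc2)C(C)(C)C)O1 | intermediate
15 | methyl 4-[(2R,5S)-5-({[tert-butyl(diphenyl)silyl]oxy}methyl)oxolan-2-yl]butanoate | COC(=O)CCC[C@@H]1CC[C@@H](CO[Si](c2ccccc2)(c2ccccc2)C(C)(C)C)O1 | intermediate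
16 | methyl 4-[(2R,5S)-5-(hydroxymethyl)oxolan-2-yl]butanoate | COC(=O)CCC[C@@H]1CC[C@@H](CO)O1 | intermediate
17 | methyl 4-[(2R,5S)-5-formyloxolan-2-yl]butanoate | COC(=O)CCC[C@@H]1CC[C@@H](C=O)O1 | intermediate
18 | methyl 4-[(2R,5S)-5-ethynyloxolan-2-yl]butanoate | COC(=O)CCC[C@@H]1CC[C@@H](C#C)O1 | intermediate
19 | octane-1,8-diol | OCCCCCCCCO | starting material
20 | 8-{[tert-butyl(dimethyl)silyl]oxy}octan-1-ol | OCCCCCCCCO[Si](C)(C)C(C)(C)C | intermediate
21 | 8-{[tert-butyl(dimethyl)silyl]oxy}octanal | O=CCCCCCCCO[Si](C)(C)C(C)(C)C | intermediate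
22 | tert-butyl{[(8E)-9-iodonon-8-en-1-yl]oxy}dimethylsilane | I/C=C/CCCCCCCO[Si](C)(C)C(C)(C)C | intermediate
23 | (8E)-9-iodonon-8-en-1-ol | I/C=C/CCCCCCCO | intermediate
24 | (8E)-9-iodonon-8-enal | I/C=C/CCCCCCC=O | intermediate
25 | (1Z,9E)-1-bromo-10-iododeca-1,9-diene | I/C=C/CCCCCC/C=C\Br | intermediate
26 | methyl 4-[(2R,5S)-5-[(3E,11Z)-12-bromododeca-3,11-dien-1-yn-1-yl]oxolan-2-yl]butanoate (CNP0170116.1) | COC(=O)CCC[C@@H]1CC[C@@H](C#C/C=C/CCCCCC/C=C\Br)O1 | target

**Count and risks**

Total step count: 20.
Longest linear sequence: 12 steps (steps 1, 2, 5 to 13 and 20; the branch from cyclopent-2-en-1-one through steps 3, 4, 5 to 13 and 20 is equally long). The C11–C20 branch has 6 steps before the coupling.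

Steps most likely to fail:

Step 5. The hindered secondary zinc alkoxide may attack the meso π-allyl complex slowly, and the ligand may not fully override the influence of the C8 center, so that the terminus is chosen with poor selectivity and the cis and trans ethers form together. The fallback reverses the roles of the partners, so that C5 arrives with the nucleophile and C8 is set on the electrophile. It sets out from 6, which is deracemised with Pd2(dba)3·CHCl3, the same ligand and KHCO3 in CH2Cl2/H2O (hydrogencarbonate as oxygen nucleophile, then loss of CO2) to (1R)-cyclopent-2-en-1-ol F1. In parallel, (E)-but-2-ene-1,4-diol is monosilylated (TBDPSCl, imidazole) to (2E)-4-{[tert-butyl(diphenyl)silyl]oxy}but-2-en-1-ol F2, which Boc2O converts into tert-butyl (2E)-4-{[tert-butyl(diphenyl)silyl]oxy}but-2-en-1-yl carbonate F3. The copper alkoxide of F1 (n-BuLi, then CuI, THF) is then coupled with F3 under [Ir(cod)Cl]2 and a BINOL-derived phosphoramidite ligand. This iridium-catalysed allylic etherification attacks the substituted allyl terminus, the ligand sets C8, and the route is rejoined at 8.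

Step 6. Cyclopentene releases little strain, so the rearrangement may stall at a mixture of 8, ring-opened triene and oligomers, and ruthenium hydrides may shift the ring alkene. The fallback gives up the carbocycle and closes the dihydrofuran by plain ring-closing metathesis of an acyclic triene. It sets out from 3. Pent-4-enal is olefinated with triethyl phosphonoacetate (Horner–Wadsworth–Emmons) to ethyl (2E)-hepta-2,6-dienoate F4, reduced with i-Bu2AlH to (2E)-hepta-2,6-dien-1-ol F5 and acylated with Boc2O to tert-butyl (2E)-hepta-2,6-dien-1-yl carbonate F6. Iridium-catalysed branched-selective allylic etherification of the copper alkoxide of 3 with F6 ([Ir(cod)Cl]2, phosphoramidite ligand, which sets C5) gives tert-butyl{[(2S)-2-{[(3R)-hepta-1,6-dien-3-yl]oxy}but-3-en-1-yl]oxy}diphenylsilane F7. With the second-generation Grubbs catalyst RuCl2(=CHPh)(PCy3)(H2IMes), F7 closes the five-membered ring between its two allylic-ether vinyl groups with irreversible loss of ethylene, and the route is rejoined at 9.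

Step 19. The Wittig reaction may give insufficient Z-selectivity with isomers that are hard to separate, and excess base may dehydrobrominate the Z-bromoalkene. The fallback installs the bromoalkene first by a stereospecific reduction and the iodide last. It sets out from 21, which CBr4/PPh3 (Corey–Fuchs-type dibromoolefination) converts into tert-butyl[(9,9-dibromonon-8-en-1-yl)oxy]dimethylsilane F8. Bu3SnH with Pd(PPh3)4 removes selectively the bromine trans to the chain and gives tert-butyl{[(8Z)-9-bromonon-8-en-1-yl]oxy}dimethylsilane F9. Acidic methanolysis gives (8Z)-9-bromonon-8-en-1-ol F10, and TEMPO/PhI(OAc)2 gives (8Z)-9-bromonon-8-enal F11. Takai olefination (CrCl2, CHI3), to which an alkenyl bromide is inert in the absence of a nickel salt, then rejoins the route at 25.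

**Further compounds**

F1 | step 5 | (1R)-cyclopent-2-en-1-ol | O[C@H]1C=CCC1
F2 | step 5 | (2E)-4-{[tert-butyl(diphenyl)silyl]oxy}but-2-en-1-ol | OC/C=C/CO[Si](c1ccccc1)(c1ccccc1)C(C)(C)C
F3 | step 5 | tert-butyl (2E)-4-{[tert-butyl(diphenyl)silyl]oxy}but-2-en-1-yl carbonate | CC(C)(C)OC(=O)OC/C=C/CO[Si](c1ccccc1)(c1ccccc1)C(C)(C)C
F4 | step 6 | ethyl (2E)-hepta-2,6-dienoate | CCOC(=O)/C=C/CCC=C
F5 | step 6 | (2E)-hepta-2,6-dien-1-ol | OC/C=C/CCC=C
F6 | step 6 | tert-butyl (2E)-hepta-2,6-dien-1-yl carbonate | CC(C)(C)OC(=O)OC/C=C/CCC=C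
F7 | step 6 | tert-butyl{[(2S)-2-{[(3R)-hepta-1,6-dien-3-yl]oxy}but-3-en-1-yl]oxy}diphenylsilane | C=C[C@@H](CO[Si](c1ccccc1)(c1ccccc1)C(C)(C)C)O[C@@H](C=C)CCC=C
F8 | step 19 | tert-butyl[(9,9-dibromonon-8-en-1-yl)oxy]dimethylsilane | BrC(Br)=CCCCCCCCO[Si](C)(C)C(C)(C)C
F9 | step 19 | tert-butyl{[(8Z)-9-bromonon-8-en-1-yl]oxy}dimethylsilane | Br/C=C\CCCCCCCO[Si](C)(C)C(C)(C)C
F10 | step 19 | (8Z)-9-bromonon-8-en-1-ol | Br/C=C\CCCCCCCO
F11 | step 19 | (8Z)-9-bromonon-8-enal | Br/C=C\CCCCCCC=O
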